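**Retrosynthetic overview**
1. Feature: ring A shares the C4a–C8a bond with ring C. The chain C8≡C8a–O1–C2–C3–C4–C4a≡C5 (an ynol ether 1,7-diyne) and an alkyne C6≡C7, with Ca on C6 and boron (the masked C7–OH) on C7, together hold all six carbons of ring A.
2. Key disconnection: a rhodium-catalysed (2+2+2) cycloaddition makes C4a–C8a, C5–C6 and C7–C8. Rings B, D and E are bought as arenes; ring C closes first (metallacycle) and ring A second, in the same step.
3. Repair: polarity alone would send boron to C6, because C8 is the nucleophilic ynol ether carbon and the carbon remote from boron is the electrophilic one. C8 therefore carries a removable SiEt3 cap that forces the first C–C bond to form at C5.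
4. Diyne: Weinreb ketone synthesis, Corey–Bakshi–Shibata reduction (sets C2), dichlorovinyl ether, elimination to the silyl ynol ether. Boronate: Heck aldehyde, propargylic bromide, enantioconvergent nickel Negishi arylation (sets Ca), borylation.
5. Endgame: oxidation of C7–B, protodesilylation at C8, hydrogenolysis of three benzyl ethers.

Key step: step 15

Assumption: where the catalyst antipode is not named (step 12 and the rhodium addition in the first fallback), a trial run fixes which antipode gives the drawn configuration; both antipodes are sold.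

**Route**

Step 1
Reactants: 1 3-bromo-4-methoxyphenol
Product: 2 4-(benzyloxy)-2-bromo-1-methoxybenzene
Conditions: BnBr, K2CO3, DMF, rt
Reagents that add atoms: benzyl bromide BrCc1ccccc1
Why: Williamson ether synthesis on the only acidic O–H, with the aryl bromide and the methyl ether inert to carbonate.

Step 2
Reactants: 3 pent-4-ynoic acid
Product: 5 N-methoxy-N-methylpent-4-ynamide, via acyl imidazole 4 (not isolated)
Conditions: 1,1'-carbonyldiimidazole, CH2Cl2, rt; then MeNH(OMe)·HCl, rt
Reagents that add atoms: N,O-dimethylhydroxylamine hydrochloride CNOC.Cl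
Why: Weinreb amide formation through the acyl imidazole is mild enough to leave the terminal alkyne untouched.

Step 3
Reactants: 2 4-(benzyloxy)-2-bromo-1-methoxybenzene; 5 N-methoxy-N-methylpent-4-ynamide
Product: 7 1-[5-(benzyloxy)-2-methoxyphenyl]pent-4-yn-1-one, via aryl Grignard reagent 6 (not isolated)
Conditions: 2 (2.2 equiv), Mg, I2 (cat.), THF, 45 °C; then 5, 0 °C to rt; 1 M HCl
Reagents that add atoms: none
Why: Weinreb ketone synthesis, in which the chelated tetrahedral intermediate stops at the ketone and the second equivalent of Grignard reagent is spent on the acidic alkyne C–H, which work-up restores.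

Step 4
Reactants: 7 1-[5-(benzyloxy)-2-methoxyphenyl]pent-4-yn-1-one
Product: 8 (1S)-1-[5-(benzyloxy)-2-methoxyphenyl]pent-4-yn-1-ol
Conditions: (R)-Me-CBS oxazaborolidine (15 mol %), catecholborane (1.6 equiv), toluene, −78 to −40 °C; MeOH, aq NaOH
Reagents that add atoms: none
Why: Corey–Bakshi–Shibata reduction, in which the (R)-oxazaborolidine treats the aryl group as the large substituent and delivers hydride to the Re face to set (S) at C2, and catecholborane replaces BH3 because it does not hydroborate the terminal alkyne in the cold.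

Step 5
Reactants: 8 (1S)-1-[5-(benzyloxy)-2-methoxyphenyl]pent-4-yn-1-ol
Product: 10 (1S)-1-[5-(benzyloxy)-2-methoxyphenyl]pent-4-yn-1-yl (E)-1,2-dichloroethenyl ether, via potassium alkoxide 9 (not isolated)
Conditions: KH (1.1 equiv), THF, 0 °C; Cl2C=CHCl (1.1 equiv), −50 °C to rt
Reagents that add atoms: trichloroethylene ClC=C(Cl)Cl
Why: Anti addition of the alkoxide to dichloroacetylene, formed in situ from trichloroethylene, gives the (E)-dichlorovinyl ether without touching the C2–O bond, so the configuration is kept, and the much less acidic alkyne C–H stays protonated.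

Step 6
Reactants: 10 (1S)-1-[5-(benzyloxy)-2-methoxyphenyl]pent-4-yn-1-yl (E)-1,2-dichloroethenyl ether
Product: 12 (1S)-1-[5-(benzyloxy)-2-methoxyphenyl]-5-(trimethylsilyl)pent-4-yn-1-yl (E)-1,2-dichloroethenyl ether, via bromomagnesium acetylide 11 (not isolated)
Conditions: EtMgBr (1.05 equiv), THF, 0 to 40 °C; Me3SiCl, rt
Reagents that add atoms: chlorotrimethylsilane C[Si](C)(C)Cl
Why: Deprotonation of the terminal alkyne by a Grignard base too weak to attack the dichlorovinyl ether, followed by C-silylation, masks C5 so that step 7 produces a single acetylide.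

Step 7
Reactants: 12 (1S)-1-[5-(benzyloxy)-2-methoxyphenyl]-5-(trimethylsilyl)pent-4-yn-1-yl (E)-1,2-dichloroethenyl ether
Product: 15 (1S)-1-[5-(benzyloxy)-2-methoxyphenyl]pent-4-yn-1-yl (triethylsilyl)ethynyl ether, via lithium alkoxyacetylide 13 (not isolated), via doubly silylated diyne 14 (not isolated)
Conditions: n-BuLi (2.2 equiv), THF, −78 to −40 °C; Et3SiCl (1.2 equiv), −78 to 0 °C; then MeOH, K2CO3 (0.3 equiv), 0 °C; product kept below 25 °C
Reagents that add atoms: chlorotriethylsilane CC[Si](Cl)(CC)CC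
Why: Dehydrochlorination and chlorine–lithium exchange convert the dichlorovinyl ether into the lithium alkoxyacetylide, which is C-silylated, and base-catalysed methanolysis should then remove the small SiMe3 group at C5 much faster than the bulkier SiEt3 group at C8.

Step 8
Reactants: 16 4-bromo-3-methoxyphenol
Product: 17 4-(benzyloxy)-1-bromo-2-methoxybenzene
Conditions: BnBr, K2CO3, DMF, rt
Reagents that add atoms: benzyl bromide BrCc1ccccc1
Why: Williamson ether synthesis on the single phenol.

Step 9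
Reactants: 17 4-(benzyloxy)-1-bromo-2-methoxybenzene
Product: 18 3-[4-(benzyloxy)-2-methoxyphenyl]propanal
Conditions: allyl alcohol (1.5 equiv), Pd(OAc)2 (3 mol %), Bu4NCl, NaHCO3, DMF, 90 °C
Reagents that add atoms: allyl alcohol C=CCO
Why: Heck arylation of allyl alcohol, in which carbopalladation at the terminal carbon, β-hydride elimination towards the carbinol and enol tautomerisation give the saturated aldehyde directly and leave the benzyl ether intact.

Step 10
Reactants: 18 3-[4-(benzyloxy)-2-methoxyphenyl]propanal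
Product: 19 rac-5-[4-(benzyloxy)-2-methoxyphenyl]-1-(trimethylsilyl)pent-1-yn-3-ol
Conditions: Me3SiC≡CH, n-BuLi, THF, −78 °C; then 18; H2O
Reagents that add atoms: ethynyltrimethylsilane C#C[Si](C)(C)C
Why: 1,2-Addition of a lithium acetylide to an aldehyde, where the racemate is acceptable because step 12 is enantioconvergent.

Step 11
Reactants: 19 rac-5-[4-(benzyloxy)-2-methoxyphenyl]-1-(trimethylsilyl)pent-1-yn-3-ol
Product: 20 rac-{3-bromo-5-[4-(benzyloxy)-2-methoxyphenyl]pent-1-yn-1-yl}trimethylsilane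
Conditions: PPh3, CBr4, CH2Cl2, 0 °C
Reagents that add atoms: tetrabromomethane BrC(Br)(Br)Br
Why: The Appel reaction turns the secondary propargylic alcohol into the bromide under neutral conditions, and the silyl group on the alkyne disfavours allene formation.

Step 12
Reactants: 20 rac-{3-bromo-5-[4-(benzyloxy)-2-methoxyphenyl]pent-1-yn-1-yl}trimethylsilane; 21 [4-(benzyloxy)phenyl]boronic acid
Product: 23 {(3R)-5-[4-(benzyloxy)-2-methoxyphenyl]-3-[4-(benzyloxy)phenyl]pent-1-yn-1-yl}trimethylsilane, via arylzinc reagent 22 (not isolated)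
Conditions: 21 (2 equiv), Et2Zn (3 equiv per 21), toluene, 60 °C; then 20, NiCl2·glyme (5 mol %), indanyl-pybox (6.5 mol %), glyme, −20 °C
Reagents that add atoms: none
Why: Nickel-catalysed enantioconvergent Negishi arylation of a racemic silyl-protected propargylic bromide, in which both enantiomers pass through one propargylic radical and the chiral pybox–nickel aryl complex decides the face of C–C bond formation and so sets Ca.

Step 13
Reactants: 23 {(3R)-5-[4-(benzyloxy)-2-methoxyphenyl]-3-[4-(benzyloxy)phenyl]pent-1-yn-1-yl}trimethylsilane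
Product: 24 4-(benzyloxy)-1-{(3S)-3-[4-(benzyloxy)phenyl]pent-4-yn-1-yl}-2-methoxybenzene
Conditions: K2CO3 (0.3 equiv), MeOH/THF, 0 °C to rt
Reagents that add atoms: none
Why: Base-catalysed methanolysis of the alkynylsilane uses a base too weak to remove the benzylic–propargylic Ca–H, so the arrangement at Ca holds and only the descriptor changes, because aryl now outranks ethynyl.

Step 14
Reactants: 24 4-(benzyloxy)-1-{(3S)-3-[4-(benzyloxy)phenyl]pent-4-yn-1-yl}-2-methoxybenzene
Product: 27 2-{(3R)-5-[4-(benzyloxy)-2-methoxyphenyl]-3-[4-(benzyloxy)phenyl]pent-1-yn-1-yl}-4,4,5,5-tetramethyl-1,3,2-dioxaborolane, via lithium acetylide 25 (not isolated), via lithium borate 26 (not isolated)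
Conditions: n-BuLi (1.0 equiv), THF, −78 °C; iPrOBpin, −78 °C; HCl·Et2O (1.0 equiv), −78 °C to rt
Reagents that add atoms: 2-isopropoxy-4,4,5,5-tetramethyl-1,3,2-dioxaborolane CC(C)OB1OC(C)(C)C(C)(C)O1
Why: Borylation of a lithium acetylide through the borate complex with anhydrous acid release, where exactly one equivalent of base at −78 °C removes only the alkyne proton and leaves Ca–H alone.

Step 15
Reactants: 15 (1S)-1-[5-(benzyloxy)-2-methoxyphenyl]pent-4-yn-1-yl (triethylsilyl)ethynyl ether; 27 2-{(3R)-5-[4-(benzyloxy)-2-methoxyphenyl]-3-[4-(benzyloxy)phenyl]pent-1-yn-1-yl}-4,4,5,5-tetramethyl-1,3,2-dioxaborolane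
Product: 28 (2S)-2-[5-(benzyloxy)-2-methoxyphenyl]-6-{(1R)-3-[4-(benzyloxy)-2-methoxyphenyl]-1-[4-(benzyloxy)phenyl]propyl}-7-(4,4,5,5-tetramethyl-1,3,2-dioxaborolan-2-yl)-8-(triethylsilyl)chroman
Conditions: [Rh(cod)2]BF4 (10 mol %), H8-BINAP (10 mol %, either antipode), H2 then Ar, CH2Cl2, rt (not above 40 °C); 15 added slowly to 27 (1.3 equiv)
Reagents that add atoms: none
Why: Proposed new method: the cationic monovalent rhodium centre should couple the two alkynes of 15 oxidatively to a rhodacyclopentadiene in which C4a–C8a is already made, so ring C closes as a six-membered ring through the tether C4–C3–C2–O1, after which 27 inserts (C5–C6) and reductive elimination from the seven-membered rhodacycle (C7–C8) closes ring A. The closest known reaction types are rhodium- and ruthenium-catalysed (2+2+2) cycloadditions of tethered diynes with alkynylboronates, and of ynol-ether- or ynamide-linked diynes capped at the heteroatom alkyne with polarised internal alkynes, but a silyl-capped ynol ether 1,7-diyne has not been combined with a branched alkynylboronate. No stereocentre is formed, and C2 and Ca are spectators because the medium is neutral, free of base and kept near room temperature. The selectivity needed is regiochemical: the boron-bearing carbon must bond to C8 and the Ca-bearing carbon to C5. With two CH termini polarity would oppose this, so the SiEt3 cap blocks migration from C8, insertion starts at the open Rh–C5 bond, rhodium goes to the boron-bearing carbon as is usual for alkynylboronates, and the bulky Ca branch stays away from silicon. The cap should also slow self-trimerisation of 15 and stabilise the secondary benzylic ynol ether against fragmentation.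

Step 16
Reactants: 28 (2S)-2-[5-(benzyloxy)-2-methoxyphenyl]-6-{(1R)-3-[4-(benzyloxy)-2-methoxyphenyl]-1-[4-(benzyloxy)phenyl]propyl}-7-(4,4,5,5-tetramethyl-1,3,2-dioxaborolan-2-yl)-8-(triethylsilyl)chroman
Product: 29 (2S)-2-[5-(benzyloxy)-2-methoxyphenyl]-6-{(1R)-3-[4-(benzyloxy)-2-methoxyphenyl]-1-[4-(benzyloxy)phenyl]propyl}-8-(triethylsilyl)chroman-7-ol
Conditions: NaBO3·4H2O (5 equiv), THF/H2O, rt to 40 °C
Reagents that add atoms: sodium perborate [Na+].[Na+].O[B-]1(O)OO[B-](O)(O)OO1
Why: Oxidation of an arylboronate, in which peroxide adds to boron and the aryl group migrates from boron to oxygen at the same carbon, while benzyl ethers, the arylsilane and both stereocentres are inert to perborate.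

Step 17
Reactants: 29 (2S)-2-[5-(benzyloxy)-2-methoxyphenyl]-6-{(1R)-3-[4-(benzyloxy)-2-methoxyphenyl]-1-[4-(benzyloxy)phenyl]propyl}-8-(triethylsilyl)chroman-7-ol
Product: 30 (2S)-2-[5-(benzyloxy)-2-methoxyphenyl]-6-{(1R)-3-[4-(benzyloxy)-2-methoxyphenyl]-1-[4-(benzyloxy)phenyl]propyl}chroman-7-ol
Conditions: CF3CO2H (3 equiv), CH2Cl2, −20 to 0 °C; aq NaHCO3
Reagents that add atoms: none
Why: Protodesilylation by ipso protonation (electrophilic aromatic substitution) should need only cold dilute acid because C8 lies ortho to both O1 and the new C7–OH, so the benzylic C2–O1 bond should not ionise and C2 should not epimerise.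

Step 18
Reactants: 30 (2S)-2-[5-(benzyloxy)-2-methoxyphenyl]-6-{(1R)-3-[4-(benzyloxy)-2-methoxyphenyl]-1-[4-(benzyloxy)phenyl]propyl}chroman-7-ol
Product: 31 (2S)-2-(5-hydroxy-2-methoxyphenyl)-6-[(1R)-3-(4-hydroxy-2-methoxyphenyl)-1-(4-hydroxyphenyl)propyl]chroman-7-ol
Conditions: H2 (1 atm), 10% Pd/C, EtOAc/MeOH, rt
Reagents that add atoms: none
Why: Hydrogenolysis of the three O-benzyl ethers is much faster than cleavage of the cyclic C2–O1 benzylic aryl ether of a flavan, so the reaction is stopped after three equivalents of hydrogen are taken up.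

**Compound list**
1 | 3-bromo-4-methoxyphenol | COc1ccc(O)cc1Br | starting material
2 | 4-(benzyloxy)-2-bromo-1-methoxybenzene | COc1ccc(OCc2ccccc2)cc1Br | intermediate
3 | pent-4-ynoic acid | C#CCCC(=O)O | starting material
4 | 1-(pent-4-ynoyl)imidazole | C#CCCC(=O)n1ccnc1 | intermediate
5 | N-methoxy-N-methylpent-4-ynamide | C#CCCC(=O)N(C)OC | intermediate
6 | [5-(benzyloxy)-2-methoxyphenyl]magnesium bromide | COc1ccc(OCc2ccccc2)cc1[Mg]Br | intermediate
7 | 1-[5-(benzyloxy)-2-methoxyphenyl]pent-4-yn-1-one | C#CCCC(=O)c1cc(OCc2ccccc2)ccc1OC | intermediate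
8 | (1S)-1-[5-(benzyloxy)-2-methoxyphenyl]pent-4-yn-1-ol | O[C@H](c1cc(OCc2ccccc2)ccc1OC)CCC#C | intermediate
9 | potassium alkoxide of 8 | [K+].[O-][C@H](c1cc(OCc2ccccc2)ccc1OC)CCC#C | intermediate
10 | (1S)-1-[5-(benzyloxy)-2-methoxyphenyl]pent-4-yn-1-yl (E)-1,2-dichloroethenyl ether | Cl/C=C(/Cl)O[C@H](c1cc(OCc2ccccc2)ccc1OC)CCC#C | intermediate
11 | bromomagnesium acetylide of 10 | Cl/C=C(/Cl)O[C@H](c1cc(OCc2ccccc2)ccc1OC)CCC#C[Mg]Br | intermediate
12 | (1S)-1-[5-(benzyloxy)-2-methoxyphenyl]-5-(trimethylsilyl)pent-4-yn-1-yl (E)-1,2-dichloroethenyl ether | Cl/C=C(/Cl)O[C@H](c1cc(OCc2ccccc2)ccc1OC)CCC#C[Si](C)(C)C | intermediate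
13 | lithium alkoxyacetylide from 12 (S at C2) | [Li]C#CO[C@H](c1cc(OCc2ccccc2)ccc1OC)CCC#C[Si](C)(C)C | intermediate
14 | (1S)-1-[5-(benzyloxy)-2-methoxyphenyl]-5-(trimethylsilyl)pent-4-yn-1-yl (triethylsilyl)ethynyl ether | CC[Si](CC)(CC)C#CO[C@H](c1cc(OCc2ccccc2)ccc1OC)CCC#C[Si](C)(C)C | intermediate
15 | (1S)-1-[5-(benzyloxy)-2-methoxyphenyl]pent-4-yn-1-yl (triethylsilyl)ethynyl ether | CC[Si](CC)(CC)C#CO[C@H](c1cc(OCc2ccccc2)ccc1OC)CCC#C | intermediate
16 | 4-bromo-3-methoxyphenol | COc1cc(O)ccc1Br | starting material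
17 | 4-(benzyloxy)-1-bromo-2-methoxybenzene | COc1cc(OCc2ccccc2)ccc1Br | intermediate
18 | 3-[4-(benzyloxy)-2-methoxyphenyl]propanal | COc1cc(OCc2ccccc2)ccc1CCC=O | intermediate
19 | rac-5-[4-(benzyloxy)-2-methoxyphenyl]-1-(trimethylsilyl)pent-1-yn-3-ol | COc1cc(OCc2ccccc2)ccc1CCC(O)C#C[Si](C)(C)C | intermediate
20 | rac-{3-bromo-5-[4-(benzyloxy)-2-methoxyphenyl]pent-1-yn-1-yl}trimethylsilane | COc1cc(OCc2ccccc2)ccc1CCC(Br)C#C[Si](C)(C)C | intermediate
21 | [4-(benzyloxy)phenyl]boronic acid | OB(O)c1ccc(OCc2ccccc2)cc1 | starting material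
22 | [4-(benzyloxy)phenyl](ethyl)zinc | CC[Zn]c1ccc(OCc2ccccc2)cc1 | intermediate
23 | {(3R)-5-[4-(benzyloxy)-2-methoxyphenyl]-3-[4-(benzyloxy)phenyl]pent-1-yn-1-yl}trimethylsilane | COc1cc(OCc2ccccc2)ccc1CC[C@H](c1ccc(OCc2ccccc2)cc1)C#C[Si](C)(C)C | intermediate
24 | 4-(benzyloxy)-1-{(3S)-3-[4-(benzyloxy)phenyl]pent-4-yn-1-yl}-2-methoxybenzene | COc1cc(OCc2ccccc2)ccc1CC[C@H](c1ccc(OCc2ccccc2)cc1)C#C | intermediate
25 | lithium acetylide of 24 (Ca unchanged) | COc1cc(OCc2ccccc2)ccc1CC[C@H](c1ccc(OCc2ccccc2)cc1)C#C[Li] | intermediate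
26 | lithium alkynyl(isopropoxy)pinacolborate from 25 (Ca unchanged) | [Li+].COc1cc(OCc2ccccc2)ccc1CC[C@H](c1ccc(OCc2ccccc2)cc1)C#C[B-]1(OC(C)C)OC(C)(C)C(C)(C)O1 | intermediate
27 | 2-{(3R)-5-[4-(benzyloxy)-2-methoxyphenyl]-3-[4-(benzyloxy)phenyl]pent-1-yn-1-yl}-4,4,5,5-tetramethyl-1,3,2-dioxaborolane | COc1cc(OCc2ccccc2)ccc1CC[C@H](c1ccc(OCc2ccccc2)cc1)C#CB1OC(C)(C)C(C)(C)O1 | intermediate
28 | (2S)-flavan with Bpin at C7, SiEt3 at C8, the (1R) Ca branch at C6 and benzyl ethers on rings B, D and E | COc1cc(OCc2ccccc2)ccc1CC[C@H](c1ccc(OCc2ccccc2)cc1)c1cc2c(c([Si](CC)(CC)CC)c1B1OC(C)(C)C(C)(C)O1)O[C@H](c1cc(OCc3ccccc3)ccc1OC)CC2 | intermediate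
29 | (2S,1R)-8-(triethylsilyl)flavan-7-ol tribenzyl ether | COc1cc(OCc2ccccc2)ccc1CC[C@H](c1ccc(OCc2ccccc2)cc1)c1cc2c(c([Si](CC)(CC)CC)c1O)O[C@H](c1cc(OCc3ccccc3)ccc1OC)CC2 | intermediate
30 | (2S,1R)-flavan-7-ol tribenzyl ether | COc1cc(OCc2ccccc2)ccc1CC[C@H](c1ccc(OCc2ccccc2)cc1)c1cc2c(cc1O)O[C@H](c1cc(OCc3ccccc3)ccc1OC)CC2 | intermediate
31 | (2S)-2-(5-hydroxy-2-methoxyphenyl)-6-[(1R)-3-(4-hydroxy-2-methoxyphenyl)-1-(4-hydroxyphenyl)propyl]chroman-7-ol (CNP0239474.1) | COc1cc(O)ccc1CC[C@H](c1ccc(O)cc1)c1cc2c(cc1O)O[C@H](c1cc(O)ccc1OC)CC2 | target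

**Step count**
Total step count: 18.
Longest linear sequence: 11 steps (16 to 31, steps 8 to 18).

**Steps most likely to fail**

1. Step 15.
What may go wrong: oxidative cyclisation of the capped ynol ether may be slow, so the free alkyne end oligomerises. Insertion of the branched alkynylboronate may be sluggish. The ynol ether may fragment if heat is applied. The final C7–C8 reductive elimination between two crowded carbons may stall.
Fallback (known chemistry only, ring A bought instead of built): it sets out from bromide 2, uses 17 and 21 on the way, and comes back to the route at target 31.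
- Ring C: 7-hydroxychroman-2-one is benzylated (BnBr, K2CO3) to 7-(benzyloxy)chroman-2-one F1. The aryllithium from 2 (n-BuLi, THF, −78 °C) adds once to the lactone to give 3-[4-(benzyloxy)-2-hydroxyphenyl]-1-[5-(benzyloxy)-2-methoxyphenyl]propan-1-one F2. Corey–Bakshi–Shibata reduction with (S)-Me-CBS and BH3·SMe2 gives the (1R)-alcohol F3, and Mitsunobu cyclisation (PPh3, DIAD) closes ring C with inversion to (2S)-7-(benzyloxy)-2-[5-(benzyloxy)-2-methoxyphenyl]chroman F4.
- Ca branch: Vilsmeier–Haack formylation (POCl3, DMF) attacks C6, para to O1 and ortho to the C7 ether, to give the 6-carbaldehyde F5. A Wittig reaction with Ph3P=CHCHO gives the (E)-enal F6. Hayashi–Miyaura 1,4-addition of 21 ([RhCl(C2H4)2]2, chiral bicyclooctadiene ligand, KOH, MeOH/H2O) sets Ca in the (3R)-3,3-diarylpropanal F7.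
- Finish: the Grignard reagent from 17 adds to F7 to give the benzylic alcohol F8, either carbinol epimer being usable. Hydrogenolysis over Pd/C removes the four benzyl ethers and the electron-rich benzylic hydroxyl group to give 31.

2. Step 7.
What may go wrong: methanolysis may discriminate poorly between the two silyl groups. Butyllithium may deprotonate the benzylic C2–H. The secondary benzylic alkynyl ether may fragment on concentration.
Fallback (the cap is given up): it sets out from 10 and comes back at 30. n-BuLi (3.3 equiv, THF, −78 to −40 °C) followed by MeOH gives (1S)-1-[5-(benzyloxy)-2-methoxyphenyl]pent-4-yn-1-yl ethynyl ether F9. Its cycloaddition with 27 under the conditions of step 15, or with Cp*RuCl(cod), gives the C8-unsubstituted (2S)-flavan 7-pinacolboronate F10. The orientation then rests on the catalyst alone and the product has to be purified by chromatography. NaBO3·4H2O converts F10 into 30.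

3. Step 12.
What may go wrong: facial selectivity may be poor with the long electron-rich side chain, or reduction and homocoupling of the bromide may outrun the cross-coupling.
Fallback (stereospecific instead of enantioconvergent): it sets out from 19 and comes back at 23. MnO2 oxidises 19 to 5-[4-(benzyloxy)-2-methoxyphenyl]-1-(trimethylsilyl)pent-1-yn-3-one F11. Noyori-type asymmetric transfer hydrogenation with RuCl(p-cymene)[(R,R)-TsDPEN] in iPrOH gives the (3R)-alcohol F12, and ClP(O)(OEt)2 with N-methylimidazole gives the (3R)-diethyl phosphate F13. The arylcopper reagent from 1-(benzyloxy)-4-bromobenzene (n-BuLi, then CuBr·SMe2) displaces the phosphate at the propargylic carbon with inversion, the silyl group blocking attack at the alkyne terminus, to give 23.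

**Further compounds**
F1 | step 15 | 7-(benzyloxy)chroman-2-one | O=C1CCc2ccc(OCc3ccccc3)cc2O1
F2 | step 15 | 3-[4-(benzyloxy)-2-hydroxyphenyl]-1-[5-(benzyloxy)-2-methoxyphenyl]propan-1-one | COc1ccc(OCc2ccccc2)cc1C(=O)CCc1ccc(OCc2ccccc2)cc1O
F3 | step 15 | 5-(benzyloxy)-2-{(3R)-3-[5-(benzyloxy)-2-methoxyphenyl]-3-hydroxypropyl}phenol | O[C@@H](c1cc(OCc2ccccc2)ccc1OC)CCc1ccc(OCc2ccccc2)cc1O
F4 | step 15 | (2S)-7-(benzyloxy)-2-[5-(benzyloxy)-2-methoxyphenyl]chroman | O1[C@H](c2cc(OCc3ccccc3)ccc2OC)CCc2ccc(OCc3ccccc3)cc12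
F5 | step 15 | (2S)-7-(benzyloxy)-2-[5-(benzyloxy)-2-methoxyphenyl]chroman-6-carbaldehyde | O1[C@H](c2cc(OCc3ccccc3)ccc2OC)CCc2cc(C=O)c(OCc3ccccc3)cc12
F6 | step 15 | (E)-3-{(2S)-7-(benzyloxy)-2-[5-(benzyloxy)-2-methoxyphenyl]chroman-6-yl}prop-2-enal | O1[C@H](c2cc(OCc3ccccc3)ccc2OC)CCc2cc(/C=C/C=O)c(OCc3ccccc3)cc12
F7 | step 15 | (3R)-3-[4-(benzyloxy)phenyl]-3-{(2S)-7-(benzyloxy)-2-[5-(benzyloxy)-2-methoxyphenyl]chroman-6-yl}propanal | O=CC[C@H](c1ccc(OCc2ccccc2)cc1)c1cc2c(cc1OCc1ccccc1)O[C@H](c1cc(OCc3ccccc3)ccc1OC)CC2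
F8 | step 15 | (3R)-1-[4-(benzyloxy)-2-methoxyphenyl]-3-[4-(benzyloxy)phenyl]-3-{(2S)-7-(benzyloxy)-2-[5-(benzyloxy)-2-methoxyphenyl]chroman-6-yl}propan-1-ol (carbinol epimers) | COc1cc(OCc2ccccc2)ccc1C(O)C[C@H](c1ccc(OCc2ccccc2)cc1)c1cc2c(cc1OCc1ccccc1)O[C@H](c1cc(OCc3ccccc3)ccc1OC)CC2
F9 | step 7 | (1S)-1-[5-(benzyloxy)-2-methoxyphenyl]pent-4-yn-1-yl ethynyl ether | C#CO[C@H](c1cc(OCc2ccccc2)ccc1OC)CCC#C
F10 | step 7 | (2S)-flavan with Bpin at C7, H at C8, the (1R) Ca branch at C6 and benzyl ethers on rings B, D and E | COc1cc(OCc2ccccc2)ccc1CC[C@H](c1ccc(OCc2ccccc2)cc1)c1cc2c(cc1B1OC(C)(C)C(C)(C)O1)O[C@H](c1cc(OCc3ccccc3)ccc1OC)CC2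
F11 | step 12 | 5-[4-(benzyloxy)-2-methoxyphenyl]-1-(trimethylsilyl)pent-1-yn-3-one | COc1cc(OCc2ccccc2)ccc1CCC(=O)C#C[Si](C)(C)C
F12 | step 12 | (3R)-5-[4-(benzyloxy)-2-methoxyphenyl]-1-(trimethylsilyl)pent-1-yn-3-ol | COc1cc(OCc2ccccc2)ccc1CC[C@@H](O)C#C[Si](C)(C)C
F13 | step 12 | (3R)-5-[4-(benzyloxy)-2-methoxyphenyl]-1-(trimethylsilyl)pent-1-yn-3-yl diethyl phosphate | COc1cc(OCc2ccccc2)ccc1CC[C@@H](OP(=O)(OCC)OCC)C#C[Si](C)(C)C
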